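**Retrosynthetic overview**
1. Target ⇐ bicyclic triene alcohol 25. Both epoxides come from the E,E-diene by catalyst-controlled epoxidation, and the C13 ketone from a silyl-protected carbinol.
2. Key step (not a ring closure at an alkene by metathesis, McMurry or vinyl-halide/aldehyde coupling): the 12-membered ring is closed by intramolecular SE2' attack of a ring allylstannane (C18–C12=C11) on the C10 aldehyde. This forms C10–C11, sets C10 and C11, and creates the C12=C18 methylene.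
3. Cyclisation precursor 24 ⇐ Negishi sp3–sp2 union (C2–C3) of ring iodide 15 with dienyl iodide 9, then α-iodination, reduction and stannylmethylation.
4. Ring fragment ⇐ desymmetrising Rh-catalysed 1,4-vinylation of 4,4-dimethylcyclohexadienone (sets C1). Chain ⇐ two Zr-catalysed carboaluminations and one Negishi coupling (both E-alkenes).
5. Ring order: the six-membered ring is present from the start (10); the 12-membered ring is formed in step 15.

Assumption: dienone 10 is purchased (otherwise one step, DDQ, from 4,4-dimethylcyclohex-2-en-1-one); bicyclic compounds are named with verticillane locants (C1 and C11 bridgeheads, C15 the CMe2 bridge, C12–C14 the three-carbon bridge, C2–C10 the nine-carbon bridge, C18 on C12, C19 on C8, C20 on C4).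

**Route**

Step 1
Reactants: 1 tert-butyl(but-3-yn-1-yloxy)dimethylsilane
Product: 3 tert-butyl{[(3E)-4-iodo-3-methylbut-3-en-1-yl]oxy}dimethylsilane, via alkenylalane 2 (not isolated)
Conditions: Me3Al (2.5 equiv), (C5H5)2ZrCl2 (0.25 equiv), CH2Cl2, 0 °C to rt; then I2, THF, −30 °C
Reagents that add atoms: trimethylaluminium C[Al](C)C; iodine II
Why: Negishi zirconium-catalysed carboalumination adds CH3 and Al syn across the terminal alkyne with methyl on the internal carbon, and iodinolysis of the C–Al bond occurs with retention, so only the E-iodoalkene forms.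

Step 2
Reactants: 3 tert-butyl{[(3E)-4-iodo-3-methylbut-3-en-1-yl]oxy}dimethylsilane; 4 (4-bromobut-1-yn-1-yl)trimethylsilane
Product: 6 tert-butyldimethyl{[(3E)-3-methyl-8-(trimethylsilyl)oct-3-en-7-yn-1-yl]oxy}silane, via alkylzinc bromide 5 (not isolated)
Conditions: 4, Zn dust, I2 (5 mol%), DMA, 80 °C; then 3, Pd(PPh3)4 (3 mol%), THF, 40 °C
Reagents that add atoms: none
Why: Negishi sp3–sp2 cross-coupling of the homopropargylic alkylzinc with the alkenyl iodide proceeds with retention of the E geometry, the C-silyl cap keeping the alkyne inert.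

Step 3
Reactants: 6 tert-butyldimethyl{[(3E)-3-methyl-8-(trimethylsilyl)oct-3-en-7-yn-1-yl]oxy}silane
Product: 7 tert-butyldimethyl{[(3E)-3-methyloct-3-en-7-yn-1-yl]oxy}silane
Conditions: K2CO3 (0.2 equiv), MeOH, rt
Reagents that add atoms: none
Why: Methanolic carbonate protodesilylates the alkynylsilane selectively, since a primary tert-butyldimethylsilyl ether is stable to these conditions.

Step 4
Reactants: 7 tert-butyldimethyl{[(3E)-3-methyloct-3-en-7-yn-1-yl]oxy}silane
Product: 9 tert-butyl{[(3E,7E)-8-iodo-3,7-dimethylocta-3,7-dien-1-yl]oxy}dimethylsilane, via alkenylalane 8 (not isolated)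
Conditions: Me3Al (2.5 equiv), (C5H5)2ZrCl2 (0.25 equiv), CH2Cl2, 0 °C to rt; then I2, THF, −30 °C
Reagents that add atoms: trimethylaluminium C[Al](C)C; iodine II
Why: A second Negishi carboalumination–iodinolysis (syn addition, retention) builds the second E-trisubstituted alkene as its alkenyl iodide while the existing trisubstituted alkene does not react.

Step 5
Reactants: 10 4,4-dimethylcyclohexa-2,5-dien-1-one
Product: 11 (5S)-5-ethenyl-4,4-dimethylcyclohex-2-en-1-one
Conditions: CH2=CHBF3K (1.1 equiv), [Rh(C8H12)2]BF4 (3 mol%; C8H12 = 1,5-cyclooctadiene), (S)-2,2'-bis(diphenylphosphino)-1,1'-binaphthyl (3.3 mol%), toluene/H2O 10:1, 100 °C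
Reagents that add atoms: potassium vinyltrifluoroborate [K+].C=C[B-](F)(F)F
Why: Hayashi–Miyaura rhodium-catalysed asymmetric 1,4-addition desymmetrises the achiral dienone (homotopic enone halves, enantiotopic faces), the (S)-BINAP–rhodium vinyl species adding to the face that gives the 5S centre (C1 of the target, as in (S)-3-substituted cyclohexanones from cyclohexenone) while the second, more hindered enone survives.

Step 6
Reactants: 11 (5S)-5-ethenyl-4,4-dimethylcyclohex-2-en-1-one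
Product: 14 (5R)-5-(hydroxymethyl)-4,4-dimethylcyclohex-2-en-1-one, via ozonide 12 (not isolated), via aldehyde 13 (not isolated)
Conditions: O3, CH2Cl2, −78 °C (Sudan Red 7B end point); Me2S, −78 °C to rt; then NaBH4 (1.5 equiv), EtOH, −78 °C
Reagents that add atoms: ozone [O-][O+]=O
Why: Ozonolysis cleaves the electron-rich vinyl group in preference to the electron-poor enone alkene and NaBH4 at −78 °C reduces only the aldehyde, the telescoping keeping the α-stereocentre from enolising (same spatial arrangement, descriptor R by priority change).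

Step 7
Reactants: 14 (5R)-5-(hydroxymethyl)-4,4-dimethylcyclohex-2-en-1-one
Product: 15 (5R)-5-(iodomethyl)-4,4-dimethylcyclohex-2-en-1-one
Conditions: I2, PPh3, imidazole, CH2Cl2, 0 °C to rt
Reagents that add atoms: iodine II
Why: Appel-type iodination converts the primary alcohol into the iodide by SN2 displacement of the alkoxyphosphonium ion without touching the ring stereocentre.

Step 8
Reactants: 15 (5R)-5-(iodomethyl)-4,4-dimethylcyclohex-2-en-1-one; 9 tert-butyl{[(3E,7E)-8-iodo-3,7-dimethylocta-3,7-dien-1-yl]oxy}dimethylsilane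
Product: 17 (5R)-5-[(2E,6E)-9-{[tert-butyl(dimethyl)silyl]oxy}-3,7-dimethylnona-2,6-dien-1-yl]-4,4-dimethylcyclohex-2-en-1-one, via alkylzinc iodide 16 (not isolated)
Conditions: 15, Zn dust (activated with BrCH2CH2Br/Me3SiCl), LiCl, THF, 30 °C; then 9, PdCl2(dppf) (5 mol%; dppf = 1,1'-bis(diphenylphosphino)ferrocene), THF, 45 °C
Reagents that add atoms: none
Why: Negishi sp3–sp2 coupling joins C2 to C3, because zinc inserts into the primary C–I bond without attacking the enone and palladium couples the alkylzinc with the alkenyl iodide with retention of the E geometry.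

Step 9
Reactants: 17 (5R)-5-[(2E,6E)-9-{[tert-butyl(dimethyl)silyl]oxy}-3,7-dimethylnona-2,6-dien-1-yl]-4,4-dimethylcyclohex-2-en-1-one
Product: 18 (5R)-5-[(2E,6E)-9-{[tert-butyl(dimethyl)silyl]oxy}-3,7-dimethylnona-2,6-dien-1-yl]-2-iodo-4,4-dimethylcyclohex-2-en-1-one
Conditions: I2 (1.5 equiv), pyridine/CH2Cl2 1:1, 0 °C to rt
Reagents that add atoms: iodine II
Why: Johnson α-iodination (pyridine conjugate addition, iodination of the enolate, elimination) places iodine only on the α-carbon of the enone, isolated trisubstituted alkenes giving no net reaction with I2/pyridine.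

Step 10
Reactants: 18 (5R)-5-[(2E,6E)-9-{[tert-butyl(dimethyl)silyl]oxy}-3,7-dimethylnona-2,6-dien-1-yl]-2-iodo-4,4-dimethylcyclohex-2-en-1-one
Product: 19 (1R,5R)-5-[(2E,6E)-9-{[tert-butyl(dimethyl)silyl]oxy}-3,7-dimethylnona-2,6-dien-1-yl]-2-iodo-4,4-dimethylcyclohex-2-en-1-ol
Conditions: (S)-1-methyl-3,3-diphenyltetrahydro-1H,3H-pyrrolo[1,2-c][1,3,2]oxazaborole (0.2 equiv), catecholborane (1.5 equiv), toluene, −78 °C
Reagents that add atoms: none
Why: Corey–Bakshi–Shibata reduction with the α-iodoalkenyl group as the large substituent gives the 1R carbinol under reagent control (oxygen trans to the side chain, hence on the ring face opposite to the one the tether must later approach), and catecholborane does not hydroborate the alkenes at −78 °C.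

Step 11
Reactants: 19 (1R,5R)-5-[(2E,6E)-9-{[tert-butyl(dimethyl)silyl]oxy}-3,7-dimethylnona-2,6-dien-1-yl]-2-iodo-4,4-dimethylcyclohex-2-en-1-ol
Product: 20 tert-butyl{[(1R,5R)-5-[(2E,6E)-9-{[tert-butyl(dimethyl)silyl]oxy}-3,7-dimethylnona-2,6-dien-1-yl]-2-iodo-4,4-dimethylcyclohex-2-en-1-yl]oxy}dimethylsilane
Conditions: TBSOTf (1.3 equiv), 2,6-lutidine, CH2Cl2, −78 to 0 °C
Reagents that add atoms: tert-butyldimethylsilyl trifluoromethanesulfonate CC(C)(C)[Si](C)(C)OS(=O)(=O)C(F)(F)F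
Why: Silylation with the silyl triflate protects the hindered secondary allylic alcohol, which must be masked for the Lewis-acid step.

Step 12
Reactants: 20 tert-butyl{[(1R,5R)-5-[(2E,6E)-9-{[tert-butyl(dimethyl)silyl]oxy}-3,7-dimethylnona-2,6-dien-1-yl]-2-iodo-4,4-dimethylcyclohex-2-en-1-yl]oxy}dimethylsilane
Product: 21 (3E,7E)-9-[(1R,5R)-5-{[tert-butyl(dimethyl)silyl]oxy}-4-iodo-2,2-dimethylcyclohex-3-en-1-yl]-3,7-dimethylnona-3,7-dien-1-ol
Conditions: camphor-10-sulfonic acid (0.1 equiv), MeOH/CH2Cl2 1:1, 0 °C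
Reagents that add atoms: none
Why: Acid-catalysed methanolysis removes the unhindered primary silyl ether much faster than the hindered secondary allylic one.

Step 13
Reactants: 21 (3E,7E)-9-[(1R,5R)-5-{[tert-butyl(dimethyl)silyl]oxy}-4-iodo-2,2-dimethylcyclohex-3-en-1-yl]-3,7-dimethylnona-3,7-dien-1-ol
Product: 23 (3E,7E)-9-[(1R,5R)-5-{[tert-butyl(dimethyl)silyl]oxy}-2,2-dimethyl-4-[(tributylstannyl)methyl]cyclohex-3-en-1-yl]-3,7-dimethylnona-3,7-dien-1-ol, via dilithio species 22 (not isolated)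
Conditions: t-BuLi (3.2 equiv), Et2O, −78 °C; then Bu3SnCH2I (1.2 equiv), −78 to −30 °C; aq. NH4Cl
Reagents that add atoms: (iodomethyl)tributylstannane CCCC[Sn](CCCC)(CCCC)CI
Why: Deprotonation of the alcohol and iodine–lithium exchange give an alkenyllithium that is alkylated (SN2) by the very reactive α-stannyl iodide to install the allylstannane, the lithium alkoxide being inert in ether at −78 °C and the low temperature suppressing silyl migration.

Step 14
Reactants: 23 (3E,7E)-9-[(1R,5R)-5-{[tert-butyl(dimethyl)silyl]oxy}-2,2-dimethyl-4-[(tributylstannyl)methyl]cyclohex-3-en-1-yl]-3,7-dimethylnona-3,7-dien-1-ol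
Product: 24 (3E,7E)-9-[(1R,5R)-5-{[tert-butyl(dimethyl)silyl]oxy}-2,2-dimethyl-4-[(tributylstannyl)methyl]cyclohex-3-en-1-yl]-3,7-dimethylnona-3,7-dienal
Conditions: Dess–Martin periodinane (1.3 equiv), NaHCO3, CH2Cl2, 0 °C; used crude at once
Reagents that add atoms: none
Why: Dess–Martin oxidation under buffered, amine-free conditions gives the β,γ-unsaturated aldehyde without alkene migration into conjugation or protodestannylation.

Step 15
Reactants: 24 (3E,7E)-9-[(1R,5R)-5-{[tert-butyl(dimethyl)silyl]oxy}-2,2-dimethyl-4-[(tributylstannyl)methyl]cyclohex-3-en-1-yl]-3,7-dimethylnona-3,7-dienal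
Product: 25 (1R,3E,7E,10R,11R,13R)-13-{[tert-butyl(dimethyl)silyl]oxy}verticilla-3,7,12(18)-trien-10-ol
Conditions: BF3·OEt2 (2.5 equiv), CH2Cl2, −78 °C, 24 added over 3 h (final 1 mM); aq. NaHCO3
Reagents that add atoms: none
Why: Intramolecular Lewis-acid-promoted SE2' addition of the allylstannane to the aldehyde (Marshall-type macrocyclisation, open antiperiplanar transition state) closes the 12-membered ring: the tether reaches C11 only on the face syn to the C1 side chain (11R, tin departing anti), and C9 must sit between H11 and C12 because the alternative placement collides with C2 and the quaternary C15 (10R), the allyl shift unveiling the C12=C18 methylene.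

Step 16
Reactants: 25 (1R,3E,7E,10R,11R,13R)-13-{[tert-butyl(dimethyl)silyl]oxy}verticilla-3,7,12(18)-trien-10-ol
Product: 26 (1R,3E,7E,10R,11R,13R)-13-{[tert-butyl(dimethyl)silyl]oxy}verticilla-3,7,12(18)-trien-10-yl acetate
Conditions: Ac2O, 4-(dimethylamino)pyridine (0.1 equiv), Et3N, CH2Cl2, 0 °C to rt
Reagents that add atoms: acetic anhydride CC(=O)OC(C)=O
Why: Nucleophile-catalysed acylation esterifies the only free hydroxyl with retention at C10.

Step 17
Reactants: 26 (1R,3E,7E,10R,11R,13R)-13-{[tert-butyl(dimethyl)silyl]oxy}verticilla-3,7,12(18)-trien-10-yl acetate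
Product: 27 (1R,3S,4S,7S,8S,10R,11R,13R)-13-{[tert-butyl(dimethyl)silyl]oxy}-3,4:7,8-diepoxyverticill-12(18)-en-10-yl acetate
Conditions: 1,2:4,5-di-O-isopropylidene-β-L-erythro-2,3-hexodiulo-2,6-pyranose (0.6 equiv), KHSO5 (as 2KHSO5·KHSO4·K2SO4, 3 equiv), K2CO3, Bu4NHSO4 (cat.), MeCN/CH2(OMe)2/aq. Na2B4O7 buffer, 0 °C
Reagents that add atoms: potassium peroxymonosulfate [K+].[O-]S(=O)(=O)OO
Why: Shi epoxidation with the L-configured ketone (the D-ketone gives R,R epoxides from E-trisubstituted alkenes of this type) delivers oxygen through the spiro transition state to give the S,S epoxide at each alkene, which is also the exposed outer face of the conformer with both vinylic methyls anti to the C12–C14 bridge, while the hindered 1,1-disubstituted allylic alkene does not react.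

Step 18
Reactants: 27 (1R,3S,4S,7S,8S,10R,11R,13R)-13-{[tert-butyl(dimethyl)silyl]oxy}-3,4:7,8-diepoxyverticill-12(18)-en-10-yl acetate
Product: 28 (1S,3S,4S,7S,8S,10R,11R,13R)-13-hydroxy-3,4:7,8-diepoxyverticill-12(18)-en-10-yl acetate
Conditions: Bu4NF (2 equiv), AcOH (2 equiv), THF, 0 °C to rt
Reagents that add atoms: none
Why: Fluoride-mediated desilylation buffered with acetic acid frees the allylic alcohol without opening the epoxides or cleaving the acetate (C1 is unchanged in space, its descriptor becoming S by priority only).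

Step 19
Reactants: 28 (1S,3S,4S,7S,8S,10R,11R,13R)-13-hydroxy-3,4:7,8-diepoxyverticill-12(18)-en-10-yl acetate
Product: 29 (1R,3S,4S,7S,8S,10R,11R)-3,4:7,8-diepoxy-13-oxoverticill-12(18)-en-10-yl acetate
Conditions: Dess–Martin periodinane (1.5 equiv), NaHCO3, CH2Cl2, 0 °C to rt
Reagents that add atoms: none
Why: Dess–Martin oxidation of the allylic alcohol gives the α-methylene ketone under buffered neutral conditions that leave the epoxides, the acetate and the exocyclic alkene position intact.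

**Compound list**
1 | tert-butyl(but-3-yn-1-yloxy)dimethylsilane | C#CCCO[Si](C)(C)C(C)(C)C | starting material
2 | [(1E)-4-{[tert-butyl(dimethyl)silyl]oxy}-2-methylbut-1-en-1-yl]dimethylalane | C[Al](C)/C=C(\C)CCO[Si](C)(C)C(C)(C)C | intermediate
3 | tert-butyl{[(3E)-4-iodo-3-methylbut-3-en-1-yl]oxy}dimethylsilane | I/C=C(\C)CCO[Si](C)(C)C(C)(C)C | intermediate
4 | (4-bromobut-1-yn-1-yl)trimethylsilane | BrCCC#C[Si](C)(C)C | starting material
5 | [4-(trimethylsilyl)but-3-yn-1-yl]zinc bromide | Br[Zn]CCC#C[Si](C)(C)C | intermediate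
6 | tert-butyldimethyl{[(3E)-3-methyl-8-(trimethylsilyl)oct-3-en-7-yn-1-yl]oxy}silane | C[Si](C)(C)C#CCC/C=C(\C)CCO[Si](C)(C)C(C)(C)C | intermediate
7 | tert-butyldimethyl{[(3E)-3-methyloct-3-en-7-yn-1-yl]oxy}silane | C#CCC/C=C(\C)CCO[Si](C)(C)C(C)(C)C | intermediate
8 | [(1E,5E)-8-{[tert-butyl(dimethyl)silyl]oxy}-2,6-dimethylocta-1,5-dien-1-yl]dimethylalane | C[Al](C)/C=C(\C)CC/C=C(\C)CCO[Si](C)(C)C(C)(C)C | intermediate
9 | tert-butyl{[(3E,7E)-8-iodo-3,7-dimethylocta-3,7-dien-1-yl]oxy}dimethylsilane | I/C=C(\C)CC/C=C(\C)CCO[Si](C)(C)C(C)(C)C | intermediate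
10 | 4,4-dimethylcyclohexa-2,5-dien-1-one | O=C1C=CC(C)(C)C=C1 | starting material
11 | (5S)-5-ethenyl-4,4-dimethylcyclohex-2-en-1-one | O=C1C=CC(C)(C)[C@H](C=C)C1 | intermediate
12 | (5R)-4,4-dimethyl-5-(1,2,4-trioxolan-3-yl)cyclohex-2-en-1-one | O=C1C=CC(C)(C)[C@H](C2OCOO2)C1 | intermediate
13 | (1R)-2,2-dimethyl-5-oxocyclohex-3-ene-1-carbaldehyde | O=C1C=CC(C)(C)[C@H](C=O)C1 | intermediate
14 | (5R)-5-(hydroxymethyl)-4,4-dimethylcyclohex-2-en-1-one | O=C1C=CC(C)(C)[C@H](CO)C1 | intermediate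
15 | (5R)-5-(iodomethyl)-4,4-dimethylcyclohex-2-en-1-one | O=C1C=CC(C)(C)[C@H](CI)C1 | intermediate
16 | {[(1R)-2,2-dimethyl-5-oxocyclohex-3-en-1-yl]methyl}zinc iodide | O=C1C=CC(C)(C)[C@H](C[Zn]I)C1 | intermediate
17 | (5R)-5-[(2E,6E)-9-{[tert-butyl(dimethyl)silyl]oxy}-3,7-dimethylnona-2,6-dien-1-yl]-4,4-dimethylcyclohex-2-en-1-one | O=C1C=CC(C)(C)[C@H](C/C=C(\C)CC/C=C(\C)CCO[Si](C)(C)C(C)(C)C)C1 | intermediate
18 | (5R)-5-[(2E,6E)-9-{[tert-butyl(dimethyl)silyl]oxy}-3,7-dimethylnona-2,6-dien-1-yl]-2-iodo-4,4-dimethylcyclohex-2-en-1-one | O=C1C(I)=CC(C)(C)[C@H](C/C=C(\C)CC/C=C(\C)CCO[Si](C)(C)C(C)(C)C)C1 | intermediate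
19 | (1R,5R)-5-[(2E,6E)-9-{[tert-butyl(dimethyl)silyl]oxy}-3,7-dimethylnona-2,6-dien-1-yl]-2-iodo-4,4-dimethylcyclohex-2-en-1-ol | O[C@H]1C(I)=CC(C)(C)[C@H](C/C=C(\C)CC/C=C(\C)CCO[Si](C)(C)C(C)(C)C)C1 | intermediate
20 | tert-butyl{[(1R,5R)-5-[(2E,6E)-9-{[tert-butyl(dimethyl)silyl]oxy}-3,7-dimethylnona-2,6-dien-1-yl]-2-iodo-4,4-dimethylcyclohex-2-en-1-yl]oxy}dimethylsilane | CC(C)(C)[Si](C)(C)O[C@H]1C(I)=CC(C)(C)[C@H](C/C=C(\C)CC/C=C(\C)CCO[Si](C)(C)C(C)(C)C)C1 | intermediate
21 | (3E,7E)-9-[(1R,5R)-5-{[tert-butyl(dimethyl)silyl]oxy}-4-iodo-2,2-dimethylcyclohex-3-en-1-yl]-3,7-dimethylnona-3,7-dien-1-ol | CC(C)(C)[Si](C)(C)O[C@H]1C(I)=CC(C)(C)[C@H](C/C=C(\C)CC/C=C(\C)CCO)C1 | intermediate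
22 | lithium (3E,7E)-9-[(1R,5R)-5-{[tert-butyl(dimethyl)silyl]oxy}-4-lithio-2,2-dimethylcyclohex-3-en-1-yl]-3,7-dimethylnona-3,7-dien-1-olate | CC(C)(C)[Si](C)(C)O[C@H]1C([Li])=CC(C)(C)[C@H](C/C=C(\C)CC/C=C(\C)CCO[Li])C1 | intermediate
23 | (3E,7E)-9-[(1R,5R)-5-{[tert-butyl(dimethyl)silyl]oxy}-2,2-dimethyl-4-[(tributylstannyl)methyl]cyclohex-3-en-1-yl]-3,7-dimethylnona-3,7-dien-1-ol | CC(C)(C)[Si](C)(C)O[C@H]1C(C[Sn](CCCC)(CCCC)CCCC)=CC(C)(C)[C@H](C/C=C(\C)CC/C=C(\C)CCO)C1 | intermediate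
24 | (3E,7E)-9-[(1R,5R)-5-{[tert-butyl(dimethyl)silyl]oxy}-2,2-dimethyl-4-[(tributylstannyl)methyl]cyclohex-3-en-1-yl]-3,7-dimethylnona-3,7-dienal | CC(C)(C)[Si](C)(C)O[C@H]1C(C[Sn](CCCC)(CCCC)CCCC)=CC(C)(C)[C@H](C/C=C(\C)CC/C=C(\C)CC=O)C1 | intermediate
25 | (1R,3E,7E,10R,11R,13R)-13-{[tert-butyl(dimethyl)silyl]oxy}verticilla-3,7,12(18)-trien-10-ol | C=C1[C@H](O[Si](C)(C)C(C)(C)C)C[C@H]2C/C=C(\C)CC/C=C(\C)C[C@@H](O)[C@@H]1C2(C)C | intermediate
26 | (1R,3E,7E,10R,11R,13R)-13-{[tert-butyl(dimethyl)silyl]oxy}verticilla-3,7,12(18)-trien-10-yl acetate | C=C1[C@H](O[Si](C)(C)C(C)(C)C)C[C@H]2C/C=C(\C)CC/C=C(\C)C[C@@H](OC(C)=O)[C@@H]1C2(C)C | intermediate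
27 | (1R,3S,4S,7S,8S,10R,11R,13R)-13-{[tert-butyl(dimethyl)silyl]oxy}-3,4:7,8-diepoxyverticill-12(18)-en-10-yl acetate | C=C1[C@H](O[Si](C)(C)C(C)(C)C)C[C@H]2C[C@@H]3O[C@@]3(C)CC[C@@H]3O[C@@]3(C)C[C@@H](OC(C)=O)[C@@H]1C2(C)C | intermediate
28 | (1S,3S,4S,7S,8S,10R,11R,13R)-13-hydroxy-3,4:7,8-diepoxyverticill-12(18)-en-10-yl acetate | C=C1[C@H](O)C[C@H]2C[C@@H]3O[C@@]3(C)CC[C@@H]3O[C@@]3(C)C[C@@H](OC(C)=O)[C@@H]1C2(C)C | intermediate
29 | (1R,3S,4S,7S,8S,10R,11R)-3,4:7,8-diepoxy-13-oxoverticill-12(18)-en-10-yl acetate (CNP0339728.1) | C=C1C(=O)C[C@H]2C[C@@H]3O[C@@]3(C)CC[C@@H]3O[C@@]3(C)C[C@@H](OC(C)=O)[C@@H]1C2(C)C | target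

**Totals**
Total step count: 19. Longest linear sequence: 16 steps (steps 1–4, then 8–19).

**Three steps most likely to fail, with fallbacks**

Step 13 (stannylmethylation). The alkenyllithium may undergo iodine exchange with the stannyl iodide or be quenched, and the alkoxide may be O-alkylated. The fallback sets out from 21 and returns at 25, replacing tin by silicon and avoiding any organolithium. Pd(PPh3)4-catalysed Kumada coupling of 21 with Me3SiCH2MgCl (4 equiv, THF, rt) gives the allylsilane alcohol (3E,7E)-9-[(1R,5R)-5-{[tert-butyl(dimethyl)silyl]oxy}-2,2-dimethyl-4-[(trimethylsilyl)methyl]cyclohex-3-en-1-yl]-3,7-dimethylnona-3,7-dien-1-ol F1. Dess–Martin oxidation gives the allylsilane aldehyde (3E,7E)-9-[(1R,5R)-5-{[tert-butyl(dimethyl)silyl]oxy}-2,2-dimethyl-4-[(trimethylsilyl)methyl]cyclohex-3-en-1-yl]-3,7-dimethylnona-3,7-dienal F2. An intramolecular Hosomi–Sakurai reaction (BF3·OEt2, CH2Cl2, −78 °C, high dilution) through the same open transition state then gives 25.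

Step 15 (macrocyclisation). The β,γ-unsaturated aldehyde may isomerise or undergo Prins chemistry before the hindered C11 attacks, and the C10 outcome rests on a transition-state argument. The fallback sets out from 24 and returns at 26, using a closed transition state followed by inversion. Iododestannylation (I2, CH2Cl2, −78 °C) gives the allylic iodide (3E,7E)-9-[(1R,5R)-5-{[tert-butyl(dimethyl)silyl]oxy}-4-(iodomethyl)-2,2-dimethylcyclohex-3-en-1-yl]-3,7-dimethylnona-3,7-dienal F3. Nozaki–Hiyama allylation with CrCl2 (THF, high dilution, rt) closes the same C10–C11 bond through a chair transition state and is expected to give the C10 epimer (1R,3E,7E,10S,11R,13R)-13-{[tert-butyl(dimethyl)silyl]oxy}verticilla-3,7,12(18)-trien-10-ol F4. Mitsunobu esterification with acetic acid (PPh3, diisopropyl azodicarboxylate, toluene) inverts C10 and gives 26 directly.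

Step 17 (double epoxidation). Four stereocentres depend on facial control at two alkenes in a flexible ring, and the acetate sits at pH about 10.5. The fallback sets out from 26 and returns at 29, moving the epoxidation to the last step under substrate control. Desilylation (Bu4NF, THF) gives the allylic alcohol (1R,3E,7E,10R,11R,13R)-13-hydroxyverticilla-3,7,12(18)-trien-10-yl acetate F5. Dess–Martin oxidation gives the dienone (1R,3E,7E,10R,11R)-13-oxoverticilla-3,7,12(18)-trien-10-yl acetate F6. mCPBA (2.2 equiv, NaHCO3, CH2Cl2, 0 °C) then epoxidises only the two electron-rich trisubstituted alkenes, from their peripheral faces in the natural-product-like conformer, to give 29.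

**Further compounds**
F1 | step 13 | (3E,7E)-9-[(1R,5R)-5-{[tert-butyl(dimethyl)silyl]oxy}-2,2-dimethyl-4-[(trimethylsilyl)methyl]cyclohex-3-en-1-yl]-3,7-dimethylnona-3,7-dien-1-ol | CC(C)(C)[Si](C)(C)O[C@H]1C(C[Si](C)(C)C)=CC(C)(C)[C@H](C/C=C(\C)CC/C=C(\C)CCO)C1
F2 | step 13 | (3E,7E)-9-[(1R,5R)-5-{[tert-butyl(dimethyl)silyl]oxy}-2,2-dimethyl-4-[(trimethylsilyl)methyl]cyclohex-3-en-1-yl]-3,7-dimethylnona-3,7-dienal | CC(C)(C)[Si](C)(C)O[C@H]1C(C[Si](C)(C)C)=CC(C)(C)[C@H](C/C=C(\C)CC/C=C(\C)CC=O)C1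
F3 | step 15 | (3E,7E)-9-[(1R,5R)-5-{[tert-butyl(dimethyl)silyl]oxy}-4-(iodomethyl)-2,2-dimethylcyclohex-3-en-1-yl]-3,7-dimethylnona-3,7-dienal | CC(C)(C)[Si](C)(C)O[C@H]1C(CI)=CC(C)(C)[C@H](C/C=C(\C)CC/C=C(\C)CC=O)C1
F4 | step 15 | (1R,3E,7E,10S,11R,13R)-13-{[tert-butyl(dimethyl)silyl]oxy}verticilla-3,7,12(18)-trien-10-ol | C=C1[C@H](O[Si](C)(C)C(C)(C)C)C[C@H]2C/C=C(\C)CC/C=C(\C)C[C@H](O)[C@@H]1C2(C)C
F5 | step 17 | (1R,3E,7E,10R,11R,13R)-13-hydroxyverticilla-3,7,12(18)-trien-10-yl acetate | C=C1[C@H](O)C[C@H]2C/C=C(\C)CC/C=C(\C)C[C@@H](OC(C)=O)[C@@H]1C2(C)C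
F6 | step 17 | (1R,3E,7E,10R,11R)-13-oxoverticilla-3,7,12(18)-trien-10-yl acetate | C=C1C(=O)C[C@H]2C/C=C(\C)CC/C=C(\C)C[C@@H](OC(C)=O)[C@@H]1C2(C)C
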